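The chemist running this flask wants the height and time of its target peak.

| flask | substrate | free catalyst | remark | time |
|---|---|---|---|---|
| dawn | 0.050 M | 0.25 mM | run made earlier |  |
| spring | 0.050 M | 0.38 mM | run made earlier |  |
| noon | 0.10 M | 0.50 mM | run made earlier |  |
| flask | 0.050 M | 0.50 mM |  | 15 d |

- dawn (time / d: target / %, substrate / %): 0.208: 1.7, 71.5; 0.500: 4.9, 47.0; 1.04: 6.1, 22.0; 2.50: 1.6, 2.2; 6.00: 0, 2.9; 15.0: 0.6, 0.1
- spring (time / d: target / %, substrate / %): 0.208: 3.8, 73.0; 0.500: 6.3, 47.9; 1.04: 10.5, 20.6; 2.50: 1.0, 0.9; 6.00: 0, 0.1; 15.0: 0, 1.8
- noon (time / d: target / %, substrate / %): 0.208: 4.2, 72.8; 0.625: 10.9, 39.4; 1.67: 5.2, 8.2; 5.00: 0.9, 1.0; 15.0: 0, 0.1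

(scatter of a reading: 1 percentage point)

- the analysis behind the earlier runs scatters by 1 percentage point, standard deviation

- when, up to 15 d, the flask holds most target
- the amount of target, in percent of the substrate charged, at that time

Substrate falls alike in the dawn, spring and noon runs, to 71.5%, 73.0% and 72.8% at 0.208 d, while target reaches 10.5% in spring, so you reckon target as a small correction to that loss. Catalyst loading, c(free catalyst)/c(substrate), does not fold the runs together: dawn and noon both stand at 0.500%, yet their top readings are 6.1% and 10.9%. So try the catalyst charge by itself. The flask's c(free catalyst) divided by dawn's is 2.00, and this catalyst ratio says how many dawn charges a flask holds.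

Top readings divided by their ratios give 6.10% for dawn, 6.91% for spring and 5.45% for noon. These figures span 1.5 percentage points, against a scatter of 1 point on each reading, and the readings only sample each peak, so you can try one number, but only as a rough one. Their mean is 6.15%, and my own reckoning for the flask is therefore 12.3%, somewhere between 0.625 d and 1.04 d, the times of those top readings.

The forecast gives 12.8% at 0.85 d, on the ground that “Target formation scales roughly with catalyst”, a little above my figure.

    substrate → intermediate (k = 1.75 × 10⁻⁵ s⁻¹)
    free catalyst + intermediate → free catalyst + target (k = 0.0471 M⁻¹ s⁻¹)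
    free catalyst → spent catalyst (k = 1.54 × 10⁻⁵ s⁻¹)
    target → over-reaction product (k = 3.22 × 10⁻⁵ s⁻¹)

The flask peaks at 0.793 d with 11.1%, when 34.8% of its catalyst is free and 65.2% is spent. Divided by the catalyst ratio, that peak gives 5.55%, beside the 5.45% reckoned from noon's top reading. The neighbour flask with 0.0013 M has a ratio of 5.20, so the mean predicts 32.0%, but its simulated peak is 18.5%.

(Readings and results were generated by integration for an exercise, and the scatter is random.)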